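Ring numbering of the quinone: C1(=O), C2(OMe), C3(H), C4(=O), C5(CH3), C6(C21H43).
Retrosynthesis: the C1 oxygen is removed first (quinone back to a phenol with its OH on C4); the benzene ring is then cut at C1–C2, C3–C4, C4–C5 and C6–C1, leaving methoxyacetylene (C2, C3) and (E)-1-diazo-3-henicosylpent-3-en-2-one (C1, C4, C5, C6).
Enabling feature: the C2 methoxy group and the C4 oxygen are 1,3-related with C3 unsubstituted between them, which is what results when the CH end of an ynol ether bonds to a ketene carbonyl carbon; C1 can enter as C–H para to the C4 hydroxyl, and C5/C6 arrive with their methyl and henicosyl groups on the vinyl unit.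
Forward order: the chain is built first (aldol of methyl tricosanoate with acetaldehyde, dehydration, Weinreb amide, methyl ketone, diazo transfer), methoxyacetylene is made in a one-step branch, the only ring forms in a single operation in step 7, and step 8 oxygenates C1.
Stereochemistry: the target has no stereocentre; the only element carried is the E alkene of the enone, set under thermodynamic control in the E1cB dehydration and consumed on aromatisation.

Key step: step 7

Remark: methyl tricosanoate is taken as the commercial form of the C23 acid; lithium and magnesium enolates, alkoxides and the tetrahedral adduct of step 4 are metallated forms of numbered compounds and are not numbered separately.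

Step 1
Reactants: 1 methyl tricosanoate; 2 acetaldehyde
Product: 3 methyl 2-henicosyl-3-hydroxybutanoate (racemic syn/anti mixture)
Conditions: LiN(iPr)2 (commercial solution), THF, −78 to −40 °C; 2, −78 °C; sat. aq NH4Cl
Reagents that add atoms: none
Why: Aldol addition of an ester lithium enolate to a small unhindered aldehyde at low temperature is routine; the two new stereocentres are left uncontrolled because both are erased by the dehydration in step 2.

Step 2
Reactants: 3 methyl 2-henicosyl-3-hydroxybutanoate
Product: 5 methyl (E)-2-henicosylbut-2-enoate, via mesylate 4 (not isolated)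
Conditions: MsCl, Et3N, CH2Cl2, 0 °C to rt; then DBU, rt to 40 °C
Reagents that add atoms: none
Why: Sulfonylation followed by E1cB elimination through the ester enolate should give mainly the more stable E (tiglate-type) alkene from either diastereomer of 3, because mesylate leaves from the conformer that keeps the β-methyl group away from the ester.

Step 3
Reactants: 5 methyl (E)-2-henicosylbut-2-enoate
Product: 6 (E)-2-henicosyl-N-methoxy-N-methylbut-2-enamide
Conditions: MeNH(OMe)·HCl, iPrMgCl, THF, −20 to 0 °C
Reagents that add atoms: N,O-dimethylhydroxylamine hydrochloride, CNOC.Cl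
Why: Direct ester aminolysis by the chloromagnesium amide of N,O-dimethylhydroxylamine (Weinreb amide formation) is well established for α-branched enoates, whose substituted α- and β-carbons suppress conjugate addition and leave the alkene geometry untouched.

Step 4
Reactants: 6 (E)-2-henicosyl-N-methoxy-N-methylbut-2-enamide
Product: 7 (E)-3-henicosylpent-3-en-2-one
Conditions: MeMgBr, THF, 0 °C; 1 M HCl
Reagents that add atoms: methylmagnesium bromide, C[Mg]Br
Why: Weinreb ketone synthesis: the magnesium-chelated tetrahedral adduct persists until the acidic quench, so only one methyl group is delivered and the methyl ketone is released on work-up.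

Step 5
Reactants: 7 (E)-3-henicosylpent-3-en-2-one
Product: 9 (E)-1-diazo-3-henicosylpent-3-en-2-one, via trifluoroacetyl diketone 8 (not isolated)
Conditions: LiN(SiMe3)2, THF, −78 °C; CF3CO2CH2CF3; 5% HCl work-up; crude 8, MsN3, Et3N, H2O (1 equiv), MeCN/THF, rt
Reagents that add atoms: methanesulfonyl azide, CS(=O)(=O)N=[N+]=[N-]
Why: Detrifluoroacetylative diazo transfer: kinetic deprotonation at the acetyl methyl group, Claisen trifluoroacetylation and Regitz-type diazo transfer with loss of the trifluoroacetyl group onto the sulfonamide nitrogen form the standard route to α'-diazo enones, and it never exposes a conjugated acyl chloride to diazomethane.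

Step 6
Reactants: 10 chloroacetaldehyde dimethyl acetal
Product: 12 methoxyacetylene, via sodium methoxyacetylide 11 (not isolated)
Conditions: NaNH2 (3 equiv), liq. NH3, −33 °C; NH3 evaporated; sat. aq NaCl, −70 °C; distilled into a cold trap and kept as a cold ClCH2CH2Cl solution
Reagents that add atoms: none
Why: Twofold base-induced elimination (methanol, then HCl) and deprotonation give the acetylide, which brine protonates to the low-boiling ynol ether; this is the standard preparation of alkoxyacetylenes from chloroacetals.

Step 7
Reactants: 9 (E)-1-diazo-3-henicosylpent-3-en-2-one; 12 methoxyacetylene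
Product: 17 3-henicosyl-5-methoxy-2-methylphenol, via vinylketene 13 (not isolated), via vinylcyclobutenone 14 (not isolated), via dienylketene 15 (not isolated), via cyclohexadienone 16 (not isolated)
Conditions: 12 (3 equiv), hν (254 nm, low-pressure Hg lamps), ClCH2CH2Cl, sealed Vycor tube, rt; then 80 °C
Reagents that add atoms: none
Why: Light expels N2 from 9 and the Wolff shift moves vinyl carbon C6 from C4 to C1 to give vinylketene 13, whose C4=C1 bond adds to the ynol ether in a [2+2] cycloaddition (the nucleophilic CH terminus C3 attacks the ketene carbonyl carbon C4 and C2 closes onto C1) to give the 4-vinylcyclobutenone 14. Heating opens 14 by reversible conrotatory four-electron cleavage of C1–C4 to dienylketene 15, and the six-membered ring closes by thermal disrotatory six-electron electrocyclisation joining C4 to C5, after which cyclohexadienone 16 enolises to phenol 17. The closest known reaction type is the Danheiser benzannulation in its photochemical diazo ketone variant with alkoxyacetylenes. No stereocentre survives, since the centres of 14 and 16 are racemic and vanish on ring opening and enolisation. The step needs a regioselective [2+2] addition, which the polarisation of the ynol ether secures, so the methoxy-bearing carbon becomes C2 and the CH carbon becomes C3. It also needs C3 and C6 cis across C2=C1 in 15, which the reversible ring opening supplies, while the E alkene keeps the C5 methyl group on the outside of the closing triene.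

Step 8
Reactants: 17 3-henicosyl-5-methoxy-2-methylphenol
Product: 18 3-henicosyl-5-methoxy-2-methyl-1,4-benzoquinone (target)
Conditions: (KSO3)2NO, KH2PO4, methyltrioctylammonium chloride (cat.), CH2Cl2/H2O, rt
Reagents that add atoms: potassium nitrosodisulfonate, [O]N(S(=O)(=O)[O-])S(=O)(=O)[O-].[K+].[K+]
Why: Teuber oxidation: one nitroxyl radical abstracts the phenolic hydrogen, a second couples at the unsubstituted para carbon C1 (activated by the adjacent methoxy group), and loss of imidodisulfonate then gives the para-quinone.

Compound list
1 | methyl tricosanoate | CCCCCCCCCCCCCCCCCCCCCCC(=O)OC | starting material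
2 | acetaldehyde | CC=O | starting material
3 | methyl 2-henicosyl-3-hydroxybutanoate (racemic syn/anti mixture) | CCCCCCCCCCCCCCCCCCCCCC(C(C)O)C(=O)OC | intermediate
4 | methyl 2-henicosyl-3-(methylsulfonyloxy)butanoate (racemic diastereomer mixture) | CCCCCCCCCCCCCCCCCCCCCC(C(C)OS(C)(=O)=O)C(=O)OC | intermediate (not isolated)
5 | methyl (E)-2-henicosylbut-2-enoate | C/C=C(/C(=O)OC)CCCCCCCCCCCCCCCCCCCCC | intermediate
6 | (E)-2-henicosyl-N-methoxy-N-methylbut-2-enamide | C/C=C(/C(=O)N(C)OC)CCCCCCCCCCCCCCCCCCCCC | intermediate
7 | (E)-3-henicosylpent-3-en-2-one | C/C=C(/C(C)=O)CCCCCCCCCCCCCCCCCCCCC | intermediate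
8 | (E)-1,1,1-trifluoro-5-henicosylhept-5-ene-2,4-dione (drawn as the diketo tautomer) | C/C=C(/C(=O)CC(=O)C(F)(F)F)CCCCCCCCCCCCCCCCCCCCC | intermediate (not isolated)
9 | (E)-1-diazo-3-henicosylpent-3-en-2-one | C/C=C(/C(=O)C=[N+]=[N-])CCCCCCCCCCCCCCCCCCCCC | intermediate
10 | chloroacetaldehyde dimethyl acetal (2-chloro-1,1-dimethoxyethane) | COC(CCl)OC | starting material
11 | sodium methoxyacetylide | COC#[C-].[Na+] | intermediate (not isolated)
12 | methoxyacetylene | COC#C | intermediate
13 | (3E)-3-henicosylpenta-1,3-dien-1-one (vinylketene) | C/C=C(/C=C=O)CCCCCCCCCCCCCCCCCCCCC | intermediate (not isolated)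
14 | 3-methoxy-4-[(2E)-tetracos-2-en-3-yl]cyclobut-2-en-1-one (racemic) | C/C=C(/C1C(=O)C=C1OC)CCCCCCCCCCCCCCCCCCCCC | intermediate (not isolated)
15 | (3E,5E)-5-henicosyl-3-methoxyhepta-1,3,5-trien-1-one (dienylketene) | C(/C=C=O)(OC)=C/C(CCCCCCCCCCCCCCCCCCCCC)=C/C | intermediate (not isolated)
16 | 5-henicosyl-3-methoxy-6-methylcyclohexa-2,4-dien-1-one (racemic) | CC1C(=O)C=C(OC)C=C1CCCCCCCCCCCCCCCCCCCCC | intermediate (not isolated)
17 | 3-henicosyl-5-methoxy-2-methylphenol | Cc1c(O)cc(OC)cc1CCCCCCCCCCCCCCCCCCCCC | intermediate
18 | 3-henicosyl-5-methoxy-2-methyl-1,4-benzoquinone | CCCCCCCCCCCCCCCCCCCCCC1=C(C)C(=O)C=C(OC)C1=O | target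

Total step count: 8. Longest linear sequence: 7 steps (steps 1 to 5, 7 and 8); step 6 is a one-step branch.

Steps most likely to fail

Step 7. The low-boiling terminal ynol ether may escape into the headspace or oligomerise under the lamp faster than it intercepts the vinylketene, which would then dimerise or acylate phenol already formed. The fallback sets out from diazo ketone 9 and replaces 12 by commercial ethoxyacetylene (CCOC#C, used in large excess from its hexane solution) in the same irradiation and heating sequence, which should give 5-ethoxy-3-henicosyl-2-methylphenol F1. Oxidation of F1 with (KSO3)2NO as in step 8 should give 5-ethoxy-3-henicosyl-2-methyl-1,4-benzoquinone F2. Acid-catalysed alkoxy exchange of this vinylogous ester in MeOH (cat. H2SO4; methanol adds to C2 and ethanol leaves) comes back to the route at target 18, bypassing 12 and 17.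

Step 5. Removal of a γ-hydrogen (C5 methyl or the first chain methylene) in competition with the acetyl hydrogens, or O- instead of C-trifluoroacetylation, would leave material that the sulfonyl azide cannot convert. The fallback sets out from ester 5: saponification (LiOH, THF/MeOH/H2O, then HCl) should give (E)-2-henicosylbut-2-enoic acid F3, and (COCl)2 with cat. DMF in CH2Cl2 should give (E)-2-henicosylbut-2-enoyl chloride F4. Acylation of Me3SiCHN2 by F4 in THF/MeCN at 0 °C (first stage of the Arndt–Eistert sequence, without amine base so that the acyl chloride is not dehydrochlorinated to a ketene) comes back to the route at diazo ketone 9; the trisubstituted alkene should resist dipolar cycloaddition.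

Step 8. Slow transfer of the water-bound radical salt to the waxy phenol, together with competing attack at the ortho carbon C3 and further oxidation of the electron-rich quinone, may erode conversion to the para-quinone. The fallback sets out from phenol 17: para-nitrosation (NaNO2, AcOH/EtOH, 0 °C) should give 3-henicosyl-5-methoxy-2-methyl-4-nitrosophenol F5 (in equilibrium with its quinone monoxime tautomer), and reduction with Na2S2O4 should give 4-amino-3-henicosyl-5-methoxy-2-methylphenol F6. Two-phase oxidation with FeCl3 in dilute HCl/Et2O should pass through 3-henicosyl-4-imino-5-methoxy-2-methylcyclohexa-2,5-dien-1-one F7, whose hydrolysis comes back to the route at target 18.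

Further compounds
F1 | step 7 | 5-ethoxy-3-henicosyl-2-methylphenol | Cc1c(O)cc(OCC)cc1CCCCCCCCCCCCCCCCCCCCC
F2 | step 7 | 5-ethoxy-3-henicosyl-2-methyl-1,4-benzoquinone | CCCCCCCCCCCCCCCCCCCCCC1=C(C)C(=O)C=C(OCC)C1=O
F3 | step 5 | (E)-2-henicosylbut-2-enoic acid | C/C=C(/C(=O)O)CCCCCCCCCCCCCCCCCCCCC
F4 | step 5 | (E)-2-henicosylbut-2-enoyl chloride | C/C=C(/C(=O)Cl)CCCCCCCCCCCCCCCCCCCCC
F5 | step 8 | 3-henicosyl-5-methoxy-2-methyl-4-nitrosophenol | Cc1c(O)cc(OC)c(N=O)c1CCCCCCCCCCCCCCCCCCCCC
F6 | step 8 | 4-amino-3-henicosyl-5-methoxy-2-methylphenol | Cc1c(O)cc(OC)c(N)c1CCCCCCCCCCCCCCCCCCCCC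
F7 | step 8 | 3-henicosyl-4-imino-5-methoxy-2-methylcyclohexa-2,5-dien-1-one | CC1=C(CCCCCCCCCCCCCCCCCCCCC)C(=N)C(OC)=CC1=O
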